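**Assumption:** the SMILES is read as 1,5-di-O-(E)-caffeoyl-4-O-succinyl-(−)-quinic acid (quinic numbering: O1, O3 and O4 on one ring face, O5 and CO2H on the other). The Box-ligand antipode in step 6 is the one that screening shows to give (1S,5R)-10.

## Retrosynthetic overview

1. Target ⇐ acidolysis of the PMB ester and two catechol acetonides ⇐ tin-directed 4-O-succinylation of a 3,4-diol ⇐ double caffeoylation (O1, O5) of PMB 3,4-O-isopropylidenequinate.
2. The quinate ⇐ 1-O-acetylquinide by lactone opening; its 3,4-diol ⇐ exo-face OsO4 dihydroxylation of a bicyclic allylic lactone.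
3. Key step: the allylic lactone ⇐ racemic 1-acetoxycyclohex-3-ene-1-carboxylic acid by Cu/bis(oxazoline) enantioconvergent radical allylic C–H lactonisation (forms C5–O, sets C1 and C5).
4. Racemic acid ⇐ Diels–Alder of butadiene with 2-acetoxyacrylic acid (from pyruvic acid); caffeoyl donor ⇐ Heck of bromocatechol acetonide with acrylic acid.
5. Ring order: carbocycle (Diels–Alder), then γ-lactone (radical step), then transient acetonide; the lactone is opened before the acylations.

## Route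

Step 1
Reactants: 1 catechol
Product: 2 2,2-dimethyl-1,3-benzodioxole
Conditions: 2,2-dimethoxypropane, cat. TsOH, toluene, reflux (MeOH removed)
Reagents that add atoms: 2,2-dimethoxypropane, COC(C)(C)OC
Why: Acid-catalysed transketalisation of the 1,2-diphenol gives the catechol acetonide, which is stable to base, Pd and acyl chloride formation.

Step 2
Reactants: 2 2,2-dimethyl-1,3-benzodioxole
Product: 3 5-bromo-2,2-dimethyl-1,3-benzodioxole
Conditions: NBS, DMF, 0 °C to rt
Reagents that add atoms: N-bromosuccinimide, O=C1CCC(=O)N1Br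
Why: Electrophilic aromatic bromination occurs para to a ring oxygen, the only activated unhindered position.

Step 3
Reactants: 3 5-bromo-2,2-dimethyl-1,3-benzodioxole; 4 acrylic acid
Product: 5 (E)-3-(2,2-dimethyl-1,3-benzodioxol-5-yl)prop-2-enoic acid
Conditions: Pd(OAc)2 (2 mol %), P(o-tol)3, Et3N, DMF, 100 °C; aq. HCl work-up
Reagents that add atoms: none
Why: Mizoroki–Heck coupling of the aryl bromide with acrylic acid gives the E-cinnamic acid through syn-insertion and syn-β-hydride elimination.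

Step 4
Reactants: 6 pyruvic acid
Product: 7 2-acetoxyprop-2-enoic acid
Conditions: Ac2O (2.2 equiv), cat. TsOH, 80 °C; then H2O, rt
Reagents that add atoms: acetic anhydride, CC(=O)OC(C)=O
Why: Acid-catalysed enol acetylation of the α-keto acid, as used for alkyl 2-acetoxyacrylates from pyruvates; the mixed anhydride is hydrolysed on work-up.

Step 5
Reactants: 7 2-acetoxyprop-2-enoic acid; 8 buta-1,3-diene
Product: 9 rac-1-acetoxycyclohex-3-ene-1-carboxylic acid
Conditions: toluene, hydroquinone (cat.), sealed tube, 110 °C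
Reagents that add atoms: none
Why: Thermal Diels–Alder reaction of the captodative dienophile builds the carbocycle and the oxygenated quaternary C1; the adduct is racemic only through the position of the ring alkene, which step 6 makes irrelevant.

Step 6
Reactants: 9 rac-1-acetoxycyclohex-3-ene-1-carboxylic acid
Product: 10 (1S,5R)-7-oxo-6-oxabicyclo[3.2.1]oct-3-en-1-yl acetate
Conditions: Cu(MeCN)4PF6 (10 mol %), enantiopure t-Bu-Box (12 mol %), PhCO3t-Bu (1.3 equiv), MeCN, 0 °C to rt
Reagents that add atoms: none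
Why: Proposed new method: Cu(I) cleaves the perester to t-BuO•, which abstracts the allylic C5–H (the C2–H2 next to the quaternary, acceptor-substituted C1 is sterically and polar deactivated), so both enantiomers of 9 give the same Cs-symmetric cyclohexenyl radical; the substrate carboxylate bound to the chiral Cu(II)–Box centre then captures one enantiotopic allyl terminus (allyl-Cu(III), C–O reductive elimination), necessarily cis, which forms the C5–O bond and fixes C1 and C5 together; the closest known reactions are the Cu/bis(oxazoline) enantioselective Kharasch–Sosnovsky allylic acyloxylation and Cu/Box enantioselective radical lactonisations of alkenoic acids.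

Step 7
Reactants: 10 (1S,5R)-7-oxo-6-oxabicyclo[3.2.1]oct-3-en-1-yl acetate
Product: 11 (1S,3R,4R,5R)-3,4-dihydroxy-7-oxo-6-oxabicyclo[3.2.1]octan-1-yl acetate
Conditions: OsO4 (2 mol %), NMO (1.3 equiv), acetone/H2O 8:1, rt
Reagents that add atoms: osmium tetroxide (cat.), O=[Os](=O)(=O)=O; N-methylmorpholine N-oxide, C[N+]1([O-])CCOCC1; water, O
Why: Upjohn syn-dihydroxylation attacks the ring face opposite the lactone bridge, placing O3 and O4 cis to each other and to the 1-acetoxy group and trans to O5.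

Step 8
Reactants: 11 (1S,3R,4R,5R)-3,4-dihydroxy-7-oxo-6-oxabicyclo[3.2.1]octan-1-yl acetate
Product: 12 1-O-acetyl-3,4-O-isopropylidene-(−)-quinide
Conditions: 2,2-dimethoxypropane, cat. TsOH, acetone, rt
Reagents that add atoms: 2,2-dimethoxypropane, COC(C)(C)OC
Why: Acid-catalysed acetonide formation on the cis-3,4-diol masks it for the later acylations.

Step 9
Reactants: 12 1-O-acetyl-3,4-O-isopropylidene-(−)-quinide
Product: 14 4-methoxybenzyl 3,4-O-isopropylidene-(−)-quinate, via lithium 3,4-O-isopropylidenequinate 13 (not isolated)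
Conditions: LiOH·H2O (2.1 equiv), THF/H2O, 0 °C to rt; evaporate; PMBCl (1.2 equiv), cat. Bu4NI, DMF, rt
Reagents that add atoms: lithium hydroxide, [Li+].[OH-]; 4-methoxybenzyl chloride, COc1ccc(CCl)cc1
Why: Irreversible saponification opens the strained γ-lactone and removes the acetate (acyl–oxygen cleavage, no stereocentre touched), and SN2 O-alkylation of the carboxylate installs the acid-labile PMB ester, leaving 1-OH and 5-OH free.

Step 10
Reactants: 14 4-methoxybenzyl 3,4-O-isopropylidene-(−)-quinate; 5 (E)-3-(2,2-dimethyl-1,3-benzodioxol-5-yl)prop-2-enoic acid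
Product: 16 4-methoxybenzyl 1,5-bis-O-[(E)-3-(2,2-dimethyl-1,3-benzodioxol-5-yl)prop-2-enoyl]-3,4-O-isopropylidene-(−)-quinate, via acyl chloride 15 (not isolated)
Conditions: 5 (2.6 equiv), (COCl)2, cat. DMF, CH2Cl2, 0 °C to rt, evaporate; then 14, DMAP (0.5 equiv), pyridine, 50 °C
Reagents that add atoms: none
Why: DMAP-catalysed acylation with the cinnamoyl chloride esterifies the secondary 5-OH and, on warming, the tertiary 1-OH, as in known 1-O-acylations of quinic acid derivatives.

Step 11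
Reactants: 16 4-methoxybenzyl 1,5-bis-O-[(E)-3-(2,2-dimethyl-1,3-benzodioxol-5-yl)prop-2-enoyl]-3,4-O-isopropylidene-(−)-quinate
Product: 17 4-methoxybenzyl 1,5-bis-O-[(E)-3-(2,2-dimethyl-1,3-benzodioxol-5-yl)prop-2-enoyl]-(−)-quinate
Conditions: AcOH/H2O 4:1, 45 °C, monitored
Reagents that add atoms: none
Why: Mild acid hydrolysis cleaves the aliphatic dioxolane much faster than the less basic aryl-oxygen ketals and leaves the PMB ester intact.

Step 12
Reactants: 17 4-methoxybenzyl 1,5-bis-O-[(E)-3-(2,2-dimethyl-1,3-benzodioxol-5-yl)prop-2-enoyl]-(−)-quinate; 18 succinic anhydride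
Product: 20 4-methoxybenzyl 1,5-bis-O-[(E)-3-(2,2-dimethyl-1,3-benzodioxol-5-yl)prop-2-enoyl]-4-O-(3-carboxypropanoyl)-(−)-quinate, via 3,4-O-dibutylstannylene acetal 19 (not isolated)
Conditions: Bu2SnO (1.05 equiv), toluene, reflux (Dean–Stark), 2 h; then succinic anhydride (1.1 equiv), 0 °C to rt; aqueous work-up
Reagents that add atoms: none
Why: Stannylene-acetal-mediated acylation of a ring cis-diol goes to the equatorial oxygen flanked by an axial one (O4 here, as in galactoside 3-O-acylation), and ring-opening of the anhydride gives the hemisuccinate directly.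

Step 13
Reactants: 20 4-methoxybenzyl 1,5-bis-O-[(E)-3-(2,2-dimethyl-1,3-benzodioxol-5-yl)prop-2-enoyl]-4-O-(3-carboxypropanoyl)-(−)-quinate
Product: 21 1,5-di-O-(E)-caffeoyl-4-O-succinyl-(−)-quinic acid (target)
Conditions: TFA/CH2Cl2/H2O/anisole (45:45:5:5), 0 °C to rt
Reagents that add atoms: none
Why: Acidolysis removes the PMB ester (cation trapped by anisole) and hydrolyses both catechol ketals in one operation, under acidic conditions that suppress acyl migration among O3, O4 and O5.

## Compound list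

1 | catechol (benzene-1,2-diol) | Oc1ccccc1O | starting material
2 | 2,2-dimethyl-1,3-benzodioxole | CC1(C)Oc2ccccc2O1 | intermediate
3 | 5-bromo-2,2-dimethyl-1,3-benzodioxole | CC1(C)Oc2ccc(Br)cc2O1 | intermediate
4 | acrylic acid | C=CC(=O)O | starting material
5 | (E)-3-(2,2-dimethyl-1,3-benzodioxol-5-yl)prop-2-enoic acid (caffeic acid acetonide) | CC1(C)Oc2ccc(/C=C/C(=O)O)cc2O1 | intermediate
6 | pyruvic acid | CC(=O)C(=O)O | starting material
7 | 2-acetoxyprop-2-enoic acid | C=C(OC(C)=O)C(=O)O | intermediate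
8 | buta-1,3-diene | C=CC=C | starting material
9 | rac-1-acetoxycyclohex-3-ene-1-carboxylic acid (racemate) | CC(=O)OC1(CC=CCC1)C(=O)O | intermediate
10 | (1S,5R)-7-oxo-6-oxabicyclo[3.2.1]oct-3-en-1-yl acetate | C1=CC[C@]2(OC(C)=O)C[C@H]1OC2=O | intermediate
11 | (1S,3R,4R,5R)-3,4-dihydroxy-7-oxo-6-oxabicyclo[3.2.1]octan-1-yl acetate (1-O-acetyl-(−)-quinide) | O[C@@H]1[C@H](O)C[C@]2(OC(C)=O)C[C@H]1OC2=O | intermediate
12 | 1-O-acetyl-3,4-O-isopropylidene-(−)-quinide (1,5-lactone; acetonide on the cis-3,4-diol) | CC1(C)O[C@@H]2[C@H](O1)C[C@]3(OC(C)=O)C[C@H]2OC3=O | intermediate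
13 | lithium 3,4-O-isopropylidene-(−)-quinate | CC1(C)O[C@@H]2[C@H](O1)C[C@@](O)(C(=O)[O-])C[C@H]2O.[Li+] | intermediate
14 | 4-methoxybenzyl 3,4-O-isopropylidene-(−)-quinate (1-OH and 5-OH free; O1, O3, O4 cis, O5 and ester trans to them) | CC1(C)O[C@@H]2[C@H](O1)C[C@@](O)(C(=O)OCc3ccc(OC)cc3)C[C@H]2O | intermediate
15 | (E)-3-(2,2-dimethyl-1,3-benzodioxol-5-yl)prop-2-enoyl chloride | CC1(C)Oc2ccc(/C=C/C(Cl)=O)cc2O1 | intermediate
16 | 4-methoxybenzyl 1,5-bis-O-[(E)-3-(2,2-dimethyl-1,3-benzodioxol-5-yl)prop-2-enoyl]-3,4-O-isopropylidene-(−)-quinate | CC1(C)O[C@@H]2[C@H](O1)C[C@@](OC(=O)/C=C/c3ccc4OC(C)(C)Oc4c3)(C(=O)OCc3ccc(OC)cc3)C[C@H]2OC(=O)/C=C/c2ccc3OC(C)(C)Oc3c2 | intermediate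
17 | 4-methoxybenzyl 1,5-bis-O-[(E)-3-(2,2-dimethyl-1,3-benzodioxol-5-yl)prop-2-enoyl]-(−)-quinate (3-OH, 4-OH free) | O[C@@H]1[C@H](O)C[C@@](OC(=O)/C=C/c2ccc3OC(C)(C)Oc3c2)(C(=O)OCc2ccc(OC)cc2)C[C@H]1OC(=O)/C=C/c1ccc2OC(C)(C)Oc2c1 | intermediate
18 | succinic anhydride | O=C1CCC(=O)O1 | starting material
19 | 3,4-O-dibutylstannylene acetal of 17 | CCCC[Sn]1(CCCC)O[C@@H]2[C@H](O1)C[C@@](OC(=O)/C=C/c3ccc4OC(C)(C)Oc4c3)(C(=O)OCc3ccc(OC)cc3)C[C@H]2OC(=O)/C=C/c2ccc3OC(C)(C)Oc3c2 | intermediate
20 | 4-methoxybenzyl 1,5-bis-O-[(E)-3-(2,2-dimethyl-1,3-benzodioxol-5-yl)prop-2-enoyl]-4-O-(3-carboxypropanoyl)-(−)-quinate (3-OH free) | OC(=O)CCC(=O)O[C@@H]1[C@H](O)C[C@@](OC(=O)/C=C/c2ccc3OC(C)(C)Oc3c2)(C(=O)OCc2ccc(OC)cc2)C[C@H]1OC(=O)/C=C/c1ccc2OC(C)(C)Oc2c1 | intermediate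
21 | 1,5-di-O-(E)-caffeoyl-4-O-succinyl-(−)-quinic acid (O1-caffeoyl, 3-OH, O4-succinyl on one face; O5-caffeoyl and CO2H on the other) | O=C(O)CCC(=O)O[C@@H]1[C@H](O)C[C@@](OC(=O)/C=C/c2ccc(O)c(O)c2)(C(=O)O)C[C@H]1OC(=O)/C=C/c1ccc(O)c(O)c1 | target

## Step count and risks

Total step count: 13. Longest linear sequence: 10 steps (steps 4–13, pyruvic acid to target); the caffeoyl donor (steps 1–3) joins at step 10.

Steps most likely to fail:

Step 6 (site selectivity of hydrogen abstraction and enantioselectivity of the radical lactonisation). The fallback sets out from 9 and comes back at 10, replacing the radical C–H step by polar halolactonisation–elimination on resolved material. Rac-9 is separated by preparative chiral SFC to give (S)-1-acetoxycyclohex-3-ene-1-carboxylic acid F1. Iodolactonisation (I2, KI, NaHCO3, H2O/CH2Cl2) gives the trans-diaxial iodolactone (1S,4R,5R)-4-iodo-7-oxo-6-oxabicyclo[3.2.1]octan-1-yl acetate F2. DBU in toluene at 80 °C then eliminates HI anti-periplanar towards C3 to give 10.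

Step 10 (acylation of the tertiary 1-OH by the bulky cinnamoyl chloride). The fallback sets out from 14 and comes back at 16, building the cinnamate units on the core instead of attaching them. Acryloyl chloride (Et3N, DMAP, CH2Cl2, 0 °C to rt) acylates both hydroxyls to give 4-methoxybenzyl 1,5-di-O-acryloyl-3,4-O-isopropylidene-(−)-quinate F3. A double Mizoroki–Heck reaction with aryl bromide 3 (Pd(OAc)2, P(o-tol)3, Et3N, DMF, 90 °C) then gives 16.

Step 12 (regioselectivity of succinylation, O4 versus O3, and acyl migration on tin). The fallback sets out from 17 and comes back at 20, differentiating the diol through stereoelectronically controlled orthoester opening. 2-Chloro-1,1,1-trimethoxyethane with cat. CSA gives the 3,4-O-(2-chloro-1-methoxyethylidene) orthoester of 17 F4. Aqueous AcOH opens it to the axial ester, the 3-O-chloroacetyl derivative of 17 with free equatorial 4-OH F5. Succinic anhydride with DMAP in pyridine gives the 3-O-chloroacetyl derivative of 20 F6, and thiourea (NaHCO3, EtOH, 50 °C) removes the chloroacetate selectively to give 20.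

## Further compounds

F1 | step 6 | (S)-1-acetoxycyclohex-3-ene-1-carboxylic acid | C1C[C@@](OC(C)=O)(C(=O)O)CC=C1
F2 | step 6 | (1S,4R,5R)-4-iodo-7-oxo-6-oxabicyclo[3.2.1]octan-1-yl acetate | I[C@@H]1CC[C@]2(OC(C)=O)C[C@H]1OC2=O
F3 | step 10 | 4-methoxybenzyl 1,5-di-O-acryloyl-3,4-O-isopropylidene-(−)-quinate | CC1(C)O[C@@H]2[C@H](O1)C[C@@](OC(=O)C=C)(C(=O)OCc3ccc(OC)cc3)C[C@H]2OC(=O)C=C
F4 | step 12 | 3,4-O-(2-chloro-1-methoxyethylidene) orthoester of 17 (orthoester carbon as a mixture) | COC1(CCl)O[C@@H]2[C@H](O1)C[C@@](OC(=O)/C=C/c3ccc4OC(C)(C)Oc4c3)(C(=O)OCc3ccc(OC)cc3)C[C@H]2OC(=O)/C=C/c2ccc3OC(C)(C)Oc3c2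
F5 | step 12 | 3-O-chloroacetyl derivative of 17 (4-OH free) | O[C@@H]1[C@H](OC(=O)CCl)C[C@@](OC(=O)/C=C/c2ccc3OC(C)(C)Oc3c2)(C(=O)OCc2ccc(OC)cc2)C[C@H]1OC(=O)/C=C/c1ccc2OC(C)(C)Oc2c1
F6 | step 12 | 3-O-chloroacetyl derivative of 20 | OC(=O)CCC(=O)O[C@@H]1[C@H](OC(=O)CCl)C[C@@](OC(=O)/C=C/c2ccc3OC(C)(C)Oc3c2)(C(=O)OCc2ccc(OC)cc2)C[C@H]1OC(=O)/C=C/c1ccc2OC(C)(C)Oc2c1
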